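**Retrosynthetic overview**
- The target is released last by fluoride cleavage of two aryl silyl ethers; its C3 hydroxyl is placed on a 3-unsubstituted flavone by C3 lithiation, borate trapping and C–B oxidation.
- Ring C is cut at C4a–C4, C4–C3 and O1–C2 into three pieces: a ring A o-iodophenol, carbon monoxide (C4) and a ring B arylacetylene (C2, C3 and the 4'-prenyloxyphenyl group).
- Feature the strategy rests on: in ring A, C8a (the carbon bearing O1) is para to the methoxy-bearing C6, and the C5 and C7 oxygens lie mirror-symmetrically about the C6···C8a axis. Ring A is therefore a symmetric 3,5-dioxygenated 4-methoxyphenol with two identical ortho carbons, so only the 6-methoxy isomer can form.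
- Ring A piece: 2-methoxyresorcinol, bis-silylation, Ir-catalysed C–H borylation para to OMe, C–B oxidation, mono-iodination. Ring B piece: 4-hydroxybenzaldehyde, O-prenylation, Seyferth–Gilbert alkynylation.
- Ring order: rings A and B are purchased benzene rings; ring C is the only ring formed, in step 7.

Key step: step 7

Remark: the enaminone intermediate of step 7 is drawn with E geometry; its push–pull double bond isomerises freely and the geometry has no consequence.

**Step 1**
Reactants: 1 2-methoxyresorcinol
Product: 2 1,3-bis(tert-butyldimethylsilyloxy)-2-methoxybenzene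
Conditions: TBSCl (2.4 equiv), imidazole (5 equiv), DMF, rt
Reagents that add atoms: tert-butyldimethylsilyl chloride, CC(C)(C)[Si](C)(C)Cl
Why: Standard silylation of phenols with a silyl chloride and imidazole; the two hydroxyls are equivalent and excess reagent should drive both to the silyl ether despite the flanking methoxy group.

**Step 2**
Reactants: 2 1,3-bis(tert-butyldimethylsilyloxy)-2-methoxybenzene
Product: 3 2-[3,5-bis(tert-butyldimethylsilyloxy)-4-methoxyphenyl]-4,4,5,5-tetramethyl-1,3,2-dioxaborolane
Conditions: [Ir(OMe)(cod)]2 (1.5 mol %), 4,4'-di-tert-butyl-2,2'-bipyridine (3 mol %), B2pin2 (1.0 equiv), THF, 80 °C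
Reagents that add atoms: bis(pinacolato)diboron, CC1(C)OB(OC1(C)C)B1OC(C)(C)C(C)(C)O1
Why: Iridium-catalysed aromatic C–H borylation is governed by sterics and avoids C–H bonds next to a substituent, so of the three ring hydrogens only the one para to the methoxy group, which has a hydrogen on each side, should be borylated.

**Step 3**
Reactants: 3 2-[3,5-bis(tert-butyldimethylsilyloxy)-4-methoxyphenyl]-4,4,5,5-tetramethyl-1,3,2-dioxaborolane
Product: 4 3,5-bis(tert-butyldimethylsilyloxy)-4-methoxyphenol
Conditions: KHSO5 (1.1 equiv, as 2KHSO5·KHSO4·K2SO4), acetone/H2O, 0 °C to rt, 15 min; NaHSO3 quench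
Reagents that add atoms: potassium peroxymonosulfate, [K+].OOS(=O)(=O)[O-]
Why: Oxidation of an arylboronate by a peroxide (peroxide adds to boron, the aryl group shifts from boron to oxygen, the borate ester hydrolyses) should give the phenol, and the short, non-basic exposure should leave the aryl silyl ethers in place.

**Step 4**
Reactants: 4 3,5-bis(tert-butyldimethylsilyloxy)-4-methoxyphenol
Product: 5 2-iodo-3,5-bis(tert-butyldimethylsilyloxy)-4-methoxyphenol
Conditions: NIS (1.0 equiv), MeCN, −20 to 0 °C, dark
Reagents that add atoms: N-iodosuccinimide, O=C1CCC(=O)N1I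
Why: Electrophilic aromatic iodination; the only two ring C–H positions are equivalent and each is activated by an ortho hydroxyl and by ortho and para silyloxy groups, so one equivalent of reagent at low temperature should give a single mono-iodide.

**Step 5**
Reactants: 6 4-hydroxybenzaldehyde; 7 prenyl bromide (1-bromo-3-methylbut-2-ene)
Product: 8 4-(3-methylbut-2-enyloxy)benzaldehyde
Conditions: K2CO3, DMF, rt
Reagents that add atoms: none
Why: Williamson ether synthesis, SN2 displacement at the primary allylic bromide by the acidic para-formyl phenoxide, which should alkylate on oxygen in a polar aprotic solvent.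

**Step 6**
Reactants: 8 4-(3-methylbut-2-enyloxy)benzaldehyde; 9 dimethyl (1-diazo-2-oxopropyl)phosphonate
Product: 10 1-ethynyl-4-(3-methylbut-2-enyloxy)benzene
Conditions: K2CO3, MeOH, 0 °C to rt
Reagents that add atoms: none
Why: Seyferth–Gilbert homologation in its Ohira–Bestmann form (methanolysis of the acetyl group, olefination of the aldehyde to a diazoalkene, loss of N2 and 1,2-hydrogen shift); the mild carbonate conditions should leave the prenyl ether alone.

**Step 7**
Reactants: 5 2-iodo-3,5-bis(tert-butyldimethylsilyloxy)-4-methoxyphenol; 10 1-ethynyl-4-(3-methylbut-2-enyloxy)benzene (1.3 equiv); 11 carbon monoxide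
Product: 14 5,7-bis(tert-butyldimethylsilyloxy)-6-methoxy-4'-prenyloxyflavone, via o-hydroxyaryl ynone 12 (not isolated), via diethylamino enone 13 (not isolated)
Conditions: PdCl2(dppf) (5 mol %), CO (1 atm, balloon), Et2NH (degassed, as solvent), 60 °C
Reagents that add atoms: diethylamine, CCNCC (its atoms appear only in intermediate 13 and are released again)
Why: Zerovalent palladium, formed in the flask from PdCl2(dppf), inserts into the C–I bond of 5, CO inserts to give an aroylpalladium species, and this couples with the amine-deprotonated alkyne 10 to release ynone 12, forming C4a–C4 and C4–C3 at the CO carbon in a carbonylative Sonogashira coupling. Diethylamine then adds in conjugate fashion to 12 to give enaminone 13, and the neighbouring phenol oxygen attacks the amine-bearing carbon and expels the amine, so ring C closes by a 6-endo addition–elimination (6-endo-trig on 13, formally 6-endo-dig on the ynone) that forms O1–C2. The closest known reaction type is the palladium-catalysed carbonylative annulation of o-iodophenols with terminal arylacetylenes in a secondary amine, which gives flavones. No stereocentre is created. Two selectivities are needed: CO insertion before alkyne transfer, which the CO atmosphere and the fast migration of the electron-rich aryl group onto CO should secure, and 6-endo closure in place of 5-exo closure to an aurone, which the secondary amine should secure by routing the ynone through 13. The position of the methoxy group is not at issue because both ortho carbons of phenol 4 were identical, and the silyl and prenyl ethers should tolerate the basic, acid-free medium.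

**Step 8**
Reactants: 14 5,7-bis(tert-butyldimethylsilyloxy)-6-methoxy-4'-prenyloxyflavone
Product: 17 5,7-bis(tert-butyldimethylsilyloxy)-3-hydroxy-6-methoxy-4'-prenyloxyflavone, via 3-lithioflavone 15 (not isolated), via lithium trimethoxyborate 16 (not isolated)
Conditions: LiN(iPr)2 (1.3 equiv), THF, −78 °C; B(OMe)3 (2 equiv), −78 to 0 °C; AcOH, 30% aq. H2O2, 0 °C
Reagents that add atoms: hydrogen peroxide, OO (the C3 oxygen); carried only by the intermediates: lithium diisopropylamide, [Li+].CC(C)[N-]C(C)C (lithium of 15 and 16) and trimethyl borate, COB(OC)OC (boron and methoxy groups of 16)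
Why: Directed C3 lithiation of a flavone by a hindered amide base next to the C4 carbonyl, trapping as the borate and peroxide oxidation of the C–B bond with carbon-to-oxygen migration is the established lithiation–borylation–oxidation route to flavonols; cold, briefly applied hydrogen peroxide should not touch the isolated prenyl olefin or the silyl ethers.

**Step 9**
Reactants: 17 5,7-bis(tert-butyldimethylsilyloxy)-3-hydroxy-6-methoxy-4'-prenyloxyflavone
Product: 18 3,5,7-trihydroxy-6-methoxy-4'-prenyloxyflavone
Conditions: Bu4NF (2.4 equiv), AcOH (2.4 equiv), THF, 0 °C to rt, under argon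
Reagents that add atoms: none
Why: Fluoride-driven desilylation of aryl silyl ethers (formation of the strong Si–F bond), buffered with acetic acid so that the freed polyphenol is not held as an air-sensitive phenoxide; no acid strong enough to ionise the prenyl ether and no reduction is involved, so the prenyl and methyl ethers should survive.

**Compound list**
1 | 2-methoxyresorcinol | COc1c(O)cccc1O | starting material
2 | 1,3-bis(tert-butyldimethylsilyloxy)-2-methoxybenzene | COc1c(O[Si](C)(C)C(C)(C)C)cccc1O[Si](C)(C)C(C)(C)C | intermediate
3 | 2-[3,5-bis(tert-butyldimethylsilyloxy)-4-methoxyphenyl]-4,4,5,5-tetramethyl-1,3,2-dioxaborolane | COc1c(O[Si](C)(C)C(C)(C)C)cc(B2OC(C)(C)C(C)(C)O2)cc1O[Si](C)(C)C(C)(C)C | intermediate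
4 | 3,5-bis(tert-butyldimethylsilyloxy)-4-methoxyphenol | COc1c(O[Si](C)(C)C(C)(C)C)cc(O)cc1O[Si](C)(C)C(C)(C)C | intermediate
5 | 2-iodo-3,5-bis(tert-butyldimethylsilyloxy)-4-methoxyphenol | COc1c(O[Si](C)(C)C(C)(C)C)cc(O)c(I)c1O[Si](C)(C)C(C)(C)C | intermediate
6 | 4-hydroxybenzaldehyde | O=Cc1ccc(O)cc1 | starting material
7 | prenyl bromide (1-bromo-3-methylbut-2-ene) | CC(C)=CCBr | starting material
8 | 4-(3-methylbut-2-enyloxy)benzaldehyde | CC(C)=CCOc1ccc(C=O)cc1 | intermediate
9 | dimethyl (1-diazo-2-oxopropyl)phosphonate | CC(=O)C(=[N+]=[N-])P(=O)(OC)OC | starting material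
10 | 1-ethynyl-4-(3-methylbut-2-enyloxy)benzene | C#Cc1ccc(OCC=C(C)C)cc1 | intermediate
11 | carbon monoxide | [C-]#[O+] | starting material
12 | 1-[2-hydroxy-5-methoxy-4,6-bis(tert-butyldimethylsilyloxy)phenyl]-3-[4-(3-methylbut-2-enyloxy)phenyl]prop-2-yn-1-one (formed in the flask in step 7) | COc1c(O[Si](C)(C)C(C)(C)C)cc(O)c(C(=O)C#Cc2ccc(OCC=C(C)C)cc2)c1O[Si](C)(C)C(C)(C)C | intermediate
13 | (E)-3-(diethylamino)-1-[2-hydroxy-5-methoxy-4,6-bis(tert-butyldimethylsilyloxy)phenyl]-3-[4-(3-methylbut-2-enyloxy)phenyl]prop-2-en-1-one (formed in the flask in step 7) | COc1c(O[Si](C)(C)C(C)(C)C)cc(O)c(C(=O)/C=C(/N(CC)CC)c2ccc(OCC=C(C)C)cc2)c1O[Si](C)(C)C(C)(C)C | intermediate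
14 | 5,7-bis(tert-butyldimethylsilyloxy)-6-methoxy-4'-prenyloxyflavone | COc1c(O[Si](C)(C)C(C)(C)C)cc2oc(-c3ccc(OCC=C(C)C)cc3)cc(=O)c2c1O[Si](C)(C)C(C)(C)C | intermediate
15 | 3-lithio-5,7-bis(tert-butyldimethylsilyloxy)-6-methoxy-4'-prenyloxyflavone (formed in the flask in step 8) | COc1c(O[Si](C)(C)C(C)(C)C)cc2oc(-c3ccc(OCC=C(C)C)cc3)c([Li])c(=O)c2c1O[Si](C)(C)C(C)(C)C | intermediate
16 | lithium [5,7-bis(tert-butyldimethylsilyloxy)-6-methoxy-4'-prenyloxyflavon-3-yl]trimethoxyborate (formed in the flask in step 8) | [Li+].COc1c(O[Si](C)(C)C(C)(C)C)cc2oc(-c3ccc(OCC=C(C)C)cc3)c([B-](OC)(OC)OC)c(=O)c2c1O[Si](C)(C)C(C)(C)C | intermediate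
17 | 5,7-bis(tert-butyldimethylsilyloxy)-3-hydroxy-6-methoxy-4'-prenyloxyflavone | COc1c(O[Si](C)(C)C(C)(C)C)cc2oc(-c3ccc(OCC=C(C)C)cc3)c(O)c(=O)c2c1O[Si](C)(C)C(C)(C)C | intermediate
18 | 3,5,7-trihydroxy-6-methoxy-4'-prenyloxyflavone | COc1c(O)cc2oc(-c3ccc(OCC=C(C)C)cc3)c(O)c(=O)c2c1O | target

**Totals**
Total step count: 9. Longest linear sequence: 7 steps (steps 1, 2, 3, 4, 7, 8, 9 from 2-methoxyresorcinol); the alkyne branch (steps 5 and 6) joins at step 7.

**Steps most likely to fail**

Step 7 (carbonylative annulation). Oxidative addition into the electron-rich C–I bond flanked by hydroxyl and silyloxy groups may be slow. Capture of the aroylpalladium species by diethylamine (amide formation), alkynylation without CO insertion followed by closure to a benzofuran, ionisation of the prenyl ether by zerovalent palladium, or silyl loss in the warm amine could then compete with the annulation.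

The fallback avoids palladium and CO and sets out from phenol 4 and alkyne 10. Magnesium-phenoxide-directed ortho-formylation of 4 (MgCl2, Et3N, paraformaldehyde, MeCN, reflux; the two ortho sites are identical) should give 2-hydroxy-5-methoxy-4,6-bis(tert-butyldimethylsilyloxy)benzaldehyde F1. Addition of the lithium acetylide of 10 (n-BuLi, THF, −78 to 0 °C, more than two equivalents because the first is consumed by the phenol) should give the racemic propargylic alcohol 1-[2-hydroxy-5-methoxy-4,6-bis(tert-butyldimethylsilyloxy)phenyl]-3-[4-(3-methylbut-2-enyloxy)phenyl]prop-2-yn-1-ol F2. Oxidation of this benzylic, propargylic alcohol with MnO2 in CH2Cl2 should give ynone 12, now isolated. Stirring 12 in Et2NH/EtOH at rt should close ring C through enaminone 13 and rejoin the route at flavone 14.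

Step 8 (C3 hydroxylation). Deprotonation at C3 may be incomplete or misdirected: the bulky 5-silyloxy group is a poor ligand for lithium, the C3 anion could add to unreacted flavone, and the base could attack the allylic position of the prenyl ether.

The fallback sets out from flavone 14. Conjugate reduction with LiBH(sec-Bu)3 in THF at −78 °C should give the flavanone lithium enolate, which is hydroxylated in the same flask with racemic 2-(phenylsulfonyl)-3-phenyloxaziridine. This should give racemic trans-5,7-bis(tert-butyldimethylsilyloxy)-3-hydroxy-6-methoxy-4'-prenyloxyflavanone F3, whose relative configuration does not matter. Dess–Martin oxidation (NaHCO3-buffered, CH2Cl2) of the secondary alcohol should give the 3,4-dione, whose enol tautomer is 3-hydroxyflavone 17, where the route is rejoined. Neither reagent should attack the prenyl olefin.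

Step 4 (mono-iodination). The phloroglucinol-type ring stays highly activated after the first iodination, so a second iodination at the other ortho carbon may compete. The free electron-rich phenol may also be oxidised by the iodinating agent.

The fallback sets out from phenol 4. Acetylation (Ac2O, pyridine, CH2Cl2) should give 3,5-bis(tert-butyldimethylsilyloxy)-4-methoxyphenyl acetate F4, which is less activated and no longer oxidisable. Iodination (NIS, catalytic CF3CO2H, MeCN, 0 °C) at one of the two identical ring positions should give 2-iodo-3,5-bis(tert-butyldimethylsilyloxy)-4-methoxyphenyl acetate F5. Aminolysis of the aryl acetate with Et2NH in THF at rt should return iodophenol 5; the same amine is the medium of step 7, so F5 could also be charged there directly.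

**Further compounds**
F1 | step 7 | 2-hydroxy-5-methoxy-4,6-bis(tert-butyldimethylsilyloxy)benzaldehyde | COc1c(O[Si](C)(C)C(C)(C)C)cc(O)c(C=O)c1O[Si](C)(C)C(C)(C)C
F2 | step 7 | 1-[2-hydroxy-5-methoxy-4,6-bis(tert-butyldimethylsilyloxy)phenyl]-3-[4-(3-methylbut-2-enyloxy)phenyl]prop-2-yn-1-ol (racemic) | COc1c(O[Si](C)(C)C(C)(C)C)cc(O)c(C(O)C#Cc2ccc(OCC=C(C)C)cc2)c1O[Si](C)(C)C(C)(C)C
F3 | step 8 | trans-5,7-bis(tert-butyldimethylsilyloxy)-3-hydroxy-6-methoxy-4'-prenyloxyflavanone (racemic; the 2R,3R enantiomer is drawn) | COc1c(O[Si](C)(C)C(C)(C)C)cc2O[C@H](c3ccc(OCC=C(C)C)cc3)[C@@H](O)C(=O)c2c1O[Si](C)(C)C(C)(C)C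
F4 | step 4 | 3,5-bis(tert-butyldimethylsilyloxy)-4-methoxyphenyl acetate | COc1c(O[Si](C)(C)C(C)(C)C)cc(OC(C)=O)cc1O[Si](C)(C)C(C)(C)C
F5 | step 4 | 2-iodo-3,5-bis(tert-butyldimethylsilyloxy)-4-methoxyphenyl acetate | COc1c(O[Si](C)(C)C(C)(C)C)cc(OC(C)=O)c(I)c1O[Si](C)(C)C(C)(C)C
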